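The constants used here were chosen freely; no experiment stands behind them.

Late in this flask, the isomer of the product climbs towards 1.8 times dissolved target, and the reckoning below holds dissolved target at its solubility while solid product is present.

    solid substrate ⇌ dissolved substrate, rate k1*(cs1 - [dissolved substrate]) while solid is left; crystals form when [dissolved substrate] > cs1 (cs1 = 34 mM, k1 = 0.18 s⁻¹)
    dissolved substrate + coupling partner → target (k2 = 5.4 M⁻¹ s⁻¹)
    solid product ⇌ target, rate k3*(cs3 - [target]) while solid is left; crystals form when [target] > cs3 (cs3 = 1.7 mM, k3 = 1.5 s⁻¹)
    2 coupling partner → self-condensation product (k4 = 0.014 M⁻¹ s⁻¹)
    target ⇌ isomer of the product (K5 = 1.8, k5 = 0.014 s⁻¹)

solid substrate 0.055 M; coupling partner 0.138 M; time 2.5 min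

- how much target and solid product together there is at 2.5 min, in percent of the solid substrate charged
- concentration of dissolved substrate in solution at 2.5 min, in percent of saturation

- target is meant together with its solid product
- a doubled species enters its step squared and goes two at a time
- solid, in amounts per volume of the solution: solid substrate, solid product
- at the start none of the solid substrate is in solution
- dissolved substrate means what is dissolved; the solid is not counted in it
- run time (flask): 2.5 min

Turned into times at the charged amounts, most constants are fast. Dissolved substrate has a half-life of 0.93 s against coupling partner, and solid substrate dissolves on a scale of 5.56 s, which is shorter than the run. The isomer's climb has a half-life of 1.49 min, reckoned with dissolved target held at 1.7 mM. Crystals exchange target on a scale of 0.667 s, which is faster than that climb. The ceiling of that climb is 3.06 mM, and the run lasts 1.68 of these half-lives. The ceiling, times the part of the climb done by the asked time, over the charge, gives 3.83%, the isomer toll: the share of the solid substrate charged that stands as isomer and not as target or solid product.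

Three settings can be turned by hand. Coupling partner does not enter the toll; solid substrate is the limiting reagent, charged at less than the partner, and dissolved substrate lasts a shorter time than the run, so its saturation reckons close to zero. The charge of solid substrate divides the toll, since it exceeds what the solution and isomer take up at the ceiling, so less charge costs more percent. Time moves the toll towards 5.56%. By hand, then, target and solid product together reach 96.2%.

The forecast gave 95.9% for y, against 96.2% by this reckoning, and 0% of saturation, holding that “The only loss is isomer”.

The flask gives 95.9% and 0% of saturation, 0.30 percentage points under the hand figure. Moved alone up or down by one factor, the settings shift y in the order solid substrate (1.1 points), then time (0.45 points), then coupling partner (under 0.05 points). With 0.014 M of solid substrate and the same time, the toll reckons to 15.1%, and that neighbour flask holds 15.2% as isomer of the product beside 72.7% as solid product, its y standing at 84.8%.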